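**Plan** (azulene numbering: C1–C3, C3a, C8a form the five-membered ring; C4–C8 complete the seven-membered ring)
1. Retrosynthesis: cut the ester C–O bond; take the C4 carbinol back through the C4 ketone to an epoxide on a C3a=C4 olefin; cut the C3–isopropyl bond (addition to a C3 enone); then cut the two seven-ring bonds C3a–C8a and C4–C5 in one step; finally cut the ethynyl–carbinol bond and the cyclopropane (nerol + CH2).
2. Enabling feature: from the quaternary ring-fusion carbon, the seven-membered ring reads C8a(CH3)–C8H2–C7H=C6(CH3)–C5H2, the imprint of a ring-opened 1-methyl-2-isopropenylcyclopropane. The two remaining ring carbons (C3a, C4) are adjacent and can come from an alkyne tied to C8a by C1–C3.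
3. Forward: cyclopropane from nerol, side-chain trimming and ethynylation, then a rhodium-catalysed intramolecular [5+2] cycloaddition that closes the five- and seven-membered rings together; enone, isopropyl addition, epoxidation, radical epoxide opening, oxidation/reduction at C4 and acylation follow.
4. Stereochemistry: C8a from the Z olefin of nerol plus a chiral dioxaborolane, carried through the cycloaddition with retention; C3 by addition anti to the angular methyl; C3a by hydrogen-atom transfer anti to the angular methyl after hydroxyl-directed epoxidation; C4 by hydroxyl-directed anti reduction.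

Key step: step 7

Assumption: the chiral dioxaborolane shows on nerol its usual sense of facial induction (the one that converts cinnamyl alcohol to the (1S,2S)-cyclopropane); if the sense were opposite, the enantiomeric controller would be used.

Step 1
Reactants: 1 nerol ((2Z)-3,7-dimethylocta-2,6-dien-1-ol)
Product: 2 [(1S,2R)-2-methyl-2-(4-methylpent-3-en-1-yl)cyclopropyl]methanol
Conditions: Et2Zn, CH2I2, DME, (4R,5R)-2-butyl-N,N,N',N'-tetramethyl-1,3,2-dioxaborolane-4,5-dicarboxamide (1.2 equiv), CH2Cl2, −10 °C to rt; aq. NH4Cl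
Reagents that add atoms: diiodomethane ICI
Why: Simmons–Smith cyclopropanation directed by the zinc alkoxide touches only the allylic olefin, the Z geometry is transferred stereospecifically so that CH2OH and the homoprenyl chain end up cis on the ring, and the chiral dioxaborolane bound to that alkoxide selects the olefin face and thereby the absolute configuration of both new stereocentres.

Step 2
Reactants: 2 [(1S,2R)-2-methyl-2-(4-methylpent-3-en-1-yl)cyclopropyl]methanol
Product: 4 (1S,2R)-2-methyl-2-(4-methylpent-3-en-1-yl)cyclopropane-1-carboxylic acid, via cyclopropanecarbaldehyde 3 (not isolated)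
Conditions: TEMPO (cat.), PhI(OAc)2 (2.2 equiv), MeCN/H2O, rt
Reagents that add atoms: water O
Why: Oxoammonium (TEMPO) oxidation of the primary alcohol passes through the aldehyde, whose hydrate is oxidized on to the acid in the aqueous medium, while the trisubstituted olefin is inert and the cyclopropyl C–H next to the carbonyl does not enolize, so the cis relationship is kept.

Step 3
Reactants: 4 (1S,2R)-2-methyl-2-(4-methylpent-3-en-1-yl)cyclopropane-1-carboxylic acid
Product: 5 1-[(1S,2R)-2-methyl-2-(4-methylpent-3-en-1-yl)cyclopropyl]ethan-1-one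
Conditions: MeLi (2.2 equiv), Et2O, 0 °C to rt; aq. NH4Cl
Reagents that add atoms: methyllithium [Li]C
Why: Addition of MeLi to the lithium carboxylate stops at the dilithium gem-diolate, which gives the methyl ketone only on hydrolysis (carboxylic acid to methyl ketone with an organolithium), and no stereocentre is touched.

Step 4
Reactants: 5 1-[(1S,2R)-2-methyl-2-(4-methylpent-3-en-1-yl)cyclopropyl]ethan-1-one
Product: 7 3-[(1R,2S)-2-acetyl-1-methylcyclopropyl]propanal, via ozonide 6 (not isolated)
Conditions: O3, CH2Cl2, −78 °C; then PPh3, −78 °C to rt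
Reagents that add atoms: ozone [O-][O+]=O
Why: Ozonolysis with reductive work-up cleaves the only C=C bond to the aldehyde and acetone, while ketone and cyclopropane are inert to ozone at −78 °C.

Step 5
Reactants: 7 3-[(1R,2S)-2-acetyl-1-methylcyclopropyl]propanal
Product: 8 1-[(1S,2R)-2-(3-hydroxypent-4-yn-1-yl)-2-methylcyclopropyl]ethan-1-one (both carbinol epimers)
Conditions: HC≡CMgBr (1.1 equiv), THF, −78 °C; aq. NH4Cl
Reagents that add atoms: ethynylmagnesium bromide C#C[Mg]Br
Why: Grignard addition at −78 °C is selective for the aldehyde over the methyl ketone, and the new carbinol centre forms without control, which does not matter because it is oxidized in step 8.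

Step 6
Reactants: 8 1-[(1S,2R)-2-(3-hydroxypent-4-yn-1-yl)-2-methylcyclopropyl]ethan-1-one (both carbinol epimers)
Product: 9 5-[(1R,2R)-1-methyl-2-(prop-1-en-2-yl)cyclopropyl]pent-1-yn-3-ol (both carbinol epimers; side chain cis to the isopropenyl group)
Conditions: Ph3PCH3Br (3.0 equiv), KOtBu (2.8 equiv), THF, 0 °C to rt
Reagents that add atoms: methyltriphenylphosphonium bromide C[P+](c1ccccc1)(c1ccccc1)c1ccccc1.[Br-]
Why: Wittig methylenation converts the methyl ketone into the isopropenyl group, the ylide is too weak a base to remove the cyclopropyl α-hydrogen (so the cis-disposed chain and isopropenyl group are retained), and an excess compensates for the free hydroxyl group.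

Step 7
Reactants: 9 5-[(1R,2R)-1-methyl-2-(prop-1-en-2-yl)cyclopropyl]pent-1-yn-3-ol (both carbinol epimers)
Product: 10 (8aR)-6,8a-dimethyl-1,2,3,5,8,8a-hexahydroazulen-3-ol (both C3 epimers)
Conditions: [Rh(CO)2Cl]2 (5 mol %), 1,2-dichloroethane (0.02 M), 80 °C, argon
Reagents that add atoms: none
Why: Proposed new method: monovalent rhodium should insert into the cyclopropane bond between the isopropenyl-bearing carbon and the quaternary carbon (strain release, assisted by the vinyl π system) to give a σ-alkyl/π-allyl rhodacycle, the alkyne held on the allyl face by the cis relationship then inserts into the Rh–C(quaternary) bond, and C(sp2)–C(sp3) reductive elimination at the distal allyl terminus releases the 1,4-cycloheptadiene; the closest known reactions are the rhodium-catalysed intramolecular [5+2] cycloadditions of alkyne-tethered vinylcyclopropanes (tether on the vinyl group) and the [5+2] mode of cis-2-ene-vinylcyclopropanes (tether on the ring, alkene partner), and the new element is a ring-attached tether combined with an alkyne and a fully substituted cyclopropane carbon. The five-membered ring closes by 5-exo-dig migratory insertion (bond C3a–C8a) and the seven-membered ring by reductive elimination from the eight-membered rhodacycle (bond C4–C5). No new stereocentre is formed: the quaternary centre is carried over with retention (retentive oxidative addition and retentive alkyl migration), so step 1 fixes the absolute configuration of the ring system, and the carbinol centre is a spectator. The step needs cleavage of the more substituted cyclopropane bond, which is secured because only that rhodacycle can be intercepted through the three-carbon tether (the alternative would have to close to a bridgehead olefin) and because a cis substituent favours cleavage of the bond it sits on. It needs coupling at the distal rather than the proximal allyl terminus ([5+2], not [3+2]), which the cis geometry (anti-configured allyl lying over the alkenyl–rhodium carbon) and the strain of the alternative bicyclo[3.3.0]octadiene favour. It must also outrun the thermal homodienyl 1,5-hydrogen shift of a cis-alkyl vinylcyclopropane, hence a temperature of at most 80 °C.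

Step 8
Reactants: 10 (8aR)-6,8a-dimethyl-1,2,3,5,8,8a-hexahydroazulen-3-ol (both C3 epimers)
Product: 11 (8aR)-6,8a-dimethyl-1,2,8,8a-tetrahydroazulen-3(5H)-one
Conditions: MnO2 (activated, excess), CH2Cl2, rt
Reagents that add atoms: none
Why: MnO2 oxidizes only the allylic alcohol under neutral conditions, which merges both carbinol epimers into one enone and avoids base-mediated migration of the ring-fusion double bond into conjugation with the second olefin.

Step 9
Reactants: 11 (8aR)-6,8a-dimethyl-1,2,8,8a-tetrahydroazulen-3(5H)-one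
Product: 12 (3R,8aR)-6,8a-dimethyl-3-(propan-2-yl)-1,2,3,5,8,8a-hexahydroazulen-3-ol
Conditions: iPrMgCl, CeCl3 (anhydrous), THF, −78 °C; aq. NH4Cl
Reagents that add atoms: isopropylmagnesium chloride CC(C)[Mg]Cl
Why: The weakly basic organocerium reagent adds 1,2 to the enolizable enone (organocerium carbonyl addition) instead of deprotonating or reducing it, and it attacks the carbonyl from the face opposite to the angular methyl group two carbons away, which places the new hydroxyl cis to that methyl (3R).

Step 10
Reactants: 12 (3R,8aR)-6,8a-dimethyl-3-(propan-2-yl)-1,2,3,5,8,8a-hexahydroazulen-3-ol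
Product: 13 the 3a,4-epoxide of 12 with the oxirane oxygen cis to the hydroxyl group and to the angular methyl group
Conditions: VO(acac)2 (5 mol %), t-BuOOH, CH2Cl2, 0 °C to rt
Reagents that add atoms: tert-butyl hydroperoxide CC(C)(C)OO
Why: Vanadium-catalysed hydroxyl-directed epoxidation delivers the oxygen from the alkoxide-bound peroxide only to the allylic double bond and to the face that carries the tertiary hydroxyl, which fixes both oxirane stereocentres cis to the hydroxyl and leaves the ring olefin untouched.

Step 11
Reactants: 13 the 3a,4-epoxide of 12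
Product: 14 (3R,3aS,4R,8aR)-6,8a-dimethyl-3-(propan-2-yl)-1,2,3,3a,4,5,8,8a-octahydroazulene-3,4-diol
Conditions: Cp2TiCl2, Zn dust, 1,4-cyclohexadiene (excess), THF, rt; aq. NaH2PO4
Reagents that add atoms: none
Why: Trivalent titanium (Cp2TiCl, formed in the flask) opens the oxirane by single-electron transfer at the more substituted carbon (titanocene-mediated reductive epoxide opening), and the resulting tertiary ring-fusion radical takes a hydrogen atom from 1,4-cyclohexadiene on its open face, opposite to the angular methyl and the two titanium-bound oxygens, which sets the ring-fusion hydrogen trans to the methyl while the C4–O bond keeps its configuration.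

Step 12
Reactants: 14 (3R,3aS,4R,8aR)-6,8a-dimethyl-3-(propan-2-yl)-1,2,3,3a,4,5,8,8a-octahydroazulene-3,4-diol
Product: 15 (3R,3aR,8aR)-3-hydroxy-6,8a-dimethyl-3-(propan-2-yl)-2,3,3a,5,8,8a-hexahydroazulen-4(1H)-one
Conditions: Dess–Martin periodinane, pyridine, CH2Cl2, 0 °C to rt
Reagents that add atoms: none
Why: Dess–Martin oxidation takes the secondary alcohol to the ketone and cannot touch the tertiary one, and the pyridine buffer suppresses acid-promoted dehydration of the β-hydroxy ketone and epimerization at the ring fusion.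

Step 13
Reactants: 15 (3R,3aR,8aR)-3-hydroxy-6,8a-dimethyl-3-(propan-2-yl)-2,3,3a,5,8,8a-hexahydroazulen-4(1H)-one
Product: 16 jaeschkeanadiol ((3R,3aS,4S,8aR)-6,8a-dimethyl-3-(propan-2-yl)-1,2,3,3a,4,5,8,8a-octahydroazulene-3,4-diol)
Conditions: SmI2 (3 equiv), MeOH, THF, 0 °C
Reagents that add atoms: none
Why: Hydroxyl-directed SmI2 reduction proceeds through a ketyl chelated to the β-hydroxyl and gives the 1,3-anti diol, here also the more stable equatorial carbinol trans to the tertiary hydroxyl and cis to the ring-fusion hydrogen (4S), without base that could cause retro-aldol cleavage.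

Step 14
Reactants: 16 jaeschkeanadiol; 17 3,4-dimethoxybenzoyl chloride
Product: 18 (3R,3aS,4S,8aR)-3-hydroxy-6,8a-dimethyl-3-(propan-2-yl)-1,2,3,3a,4,5,8,8a-octahydroazulen-4-yl 3,4-dimethoxybenzoate
Conditions: Et3N, DMAP (cat.), CH2Cl2, 0 °C to rt
Reagents that add atoms: none
Why: DMAP-catalysed acylation with the acid chloride esterifies the secondary hydroxyl only, since the tertiary isopropyl carbinol is too hindered to react.

**Compound list**
1 | nerol, (2Z)-3,7-dimethylocta-2,6-dien-1-ol | CC(C)=CCC/C(C)=C\CO | starting material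
2 | [(1S,2R)-2-methyl-2-(4-methylpent-3-en-1-yl)cyclopropyl]methanol | OC[C@H]1C[C@@]1(C)CCC=C(C)C | intermediate
3 | (1S,2R)-2-methyl-2-(4-methylpent-3-en-1-yl)cyclopropane-1-carbaldehyde | O=C[C@H]1C[C@@]1(C)CCC=C(C)C | intermediate
4 | (1S,2R)-2-methyl-2-(4-methylpent-3-en-1-yl)cyclopropane-1-carboxylic acid | OC(=O)[C@H]1C[C@@]1(C)CCC=C(C)C | intermediate
5 | 1-[(1S,2R)-2-methyl-2-(4-methylpent-3-en-1-yl)cyclopropyl]ethan-1-one | CC(=O)[C@H]1C[C@@]1(C)CCC=C(C)C | intermediate
6 | secondary ozonide of 5, 1-[(1S,2R)-2-[2-(5,5-dimethyl-1,2,4-trioxolan-3-yl)ethyl]-2-methylcyclopropyl]ethan-1-one | CC(=O)[C@H]1C[C@@]1(C)CCC1OOC(C)(C)O1 | intermediate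
7 | 3-[(1R,2S)-2-acetyl-1-methylcyclopropyl]propanal | CC(=O)[C@H]1C[C@@]1(C)CCC=O | intermediate
8 | 1-[(1S,2R)-2-(3-hydroxypent-4-yn-1-yl)-2-methylcyclopropyl]ethan-1-one, both carbinol epimers | CC(=O)[C@H]1C[C@@]1(C)CCC(O)C#C | intermediate
9 | 5-[(1R,2R)-1-methyl-2-(prop-1-en-2-yl)cyclopropyl]pent-1-yn-3-ol, both carbinol epimers | C=C(C)[C@H]1C[C@@]1(C)CCC(O)C#C | intermediate
10 | (8aR)-6,8a-dimethyl-1,2,3,5,8,8a-hexahydroazulen-3-ol, both C3 epimers | OC1CC[C@]2(C)CC=C(C)CC=C12 | intermediate
11 | (8aR)-6,8a-dimethyl-1,2,8,8a-tetrahydroazulen-3(5H)-one | O=C1CC[C@]2(C)CC=C(C)CC=C12 | intermediate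
12 | (3R,8aR)-6,8a-dimethyl-3-(propan-2-yl)-1,2,3,5,8,8a-hexahydroazulen-3-ol | CC(C)[C@]1(O)CC[C@]2(C)CC=C(C)CC=C12 | intermediate
13 | 3a,4-epoxide of 12, oxirane oxygen cis to the hydroxyl and the angular methyl | CC(C)[C@]1(O)CC[C@]2(C)CC=C(C)C[C@H]3O[C@@]123 | intermediate
14 | (3R,3aS,4R,8aR)-6,8a-dimethyl-3-(propan-2-yl)-1,2,3,3a,4,5,8,8a-octahydroazulene-3,4-diol (C4 epimer of jaeschkeanadiol) | CC(C)[C@]1(O)CC[C@]2(C)CC=C(C)C[C@@H](O)[C@@H]12 | intermediate
15 | (3R,3aR,8aR)-3-hydroxy-6,8a-dimethyl-3-(propan-2-yl)-2,3,3a,5,8,8a-hexahydroazulen-4(1H)-one | CC(C)[C@]1(O)CC[C@]2(C)CC=C(C)CC(=O)[C@@H]12 | intermediate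
16 | jaeschkeanadiol, (3R,3aS,4S,8aR)-6,8a-dimethyl-3-(propan-2-yl)-1,2,3,3a,4,5,8,8a-octahydroazulene-3,4-diol | CC(C)[C@]1(O)CC[C@]2(C)CC=C(C)C[C@H](O)[C@@H]12 | intermediate
17 | 3,4-dimethoxybenzoyl chloride | COc1ccc(C(Cl)=O)cc1OC | starting material
18 | (3R,3aS,4S,8aR)-3-hydroxy-6,8a-dimethyl-3-(propan-2-yl)-1,2,3,3a,4,5,8,8a-octahydroazulen-4-yl 3,4-dimethoxybenzoate | COc1ccc(C(=O)O[C@H]2CC(C)=CC[C@@]3(C)CC[C@@](O)(C(C)C)[C@H]23)cc1OC | target

Total step count: 14. Longest linear sequence: 14 steps (nerol to 18).

**Steps most likely to fail**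

Step 7. The risks are rhodium insertion into the less substituted cyclopropane bond, coupling at the proximal allyl terminus ([3+2]), failure of the tertiary alkyl–rhodium to insert the alkyne, or a thermal 1,5-hydrogen shift that destroys the vinylcyclopropane. The fallback runs from 9 back to 11 with known reactions only. Semi-hydrogenation of the alkyne (H2, Pd/CaCO3 poisoned with Pb(OAc)2, quinoline) would give 5-[(1R,2R)-1-methyl-2-(prop-1-en-2-yl)cyclopropyl]pent-1-en-3-ol F1. This cis-2-ene-vinylcyclopropane belongs to the class known to give [5+2] adducts with [Rh(CO)2Cl]2, here (8aR)-6,8a-dimethyl-1,2,3,3a,4,5,8,8a-octahydroazulen-3-ol F2; its ring-fusion hydrogen is expected cis to the methyl group, but that centre is erased below. Dess–Martin oxidation would give (8aR)-6,8a-dimethyl-2,3a,4,5,8,8a-hexahydroazulen-3(1H)-one F3. The more substituted trimethylsilyl enol ether F4 (Me3SiCl, NaI, Et3N, MeCN, equilibrating conditions) and Saegusa–Ito dehydrogenation (Pd(OAc)2, MeCN) would then install the ring-fusion double bond and give 11.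

Step 11. The risks are hydrogen-atom transfer to the wrong face of the ring-fusion radical, or capture of the radical by a second titanium followed by β-elimination (deoxygenation back to the olefin). The fallback runs from 7 back to 15 and encodes the C4 carbonyl before the cycloaddition as an alkenylsilane. Addition of lithiated benzyl(ethynyl)dimethylsilane to 7 (THF, −78 °C) would give 1-[(1S,2R)-2-{5-[benzyl(dimethyl)silyl]-3-hydroxypent-4-yn-1-yl}-2-methylcyclopropyl]ethan-1-one F5. Wittig methylenation as in step 6 would give 1-[benzyl(dimethyl)silyl]-5-[(1R,2R)-1-methyl-2-(prop-1-en-2-yl)cyclopropyl]pent-1-yn-3-ol F6. The cycloaddition of step 7 would give (8aR)-4-[benzyl(dimethyl)silyl]-6,8a-dimethyl-1,2,3,5,8,8a-hexahydroazulen-3-ol F7. MnO2 would give the silyl dienone (8aR)-4-[benzyl(dimethyl)silyl]-6,8a-dimethyl-1,2,8,8a-tetrahydroazulen-3(5H)-one F8. Isopropyl addition as in step 9 would give (3R,8aR)-4-[benzyl(dimethyl)silyl]-6,8a-dimethyl-3-(propan-2-yl)-1,2,3,5,8,8a-hexahydroazulen-3-ol F9. Its cis-γ-hydroxy alkenylsilane would be oxidized (Bu4NF, THF; then KHCO3, H2O2, MeOH; Tamao–Fleming oxidation through the cyclic siloxane) to the enol, which should tautomerize under the mildly basic conditions to the hydrogen-bonded trans-fused ketone 15.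

Step 9. The risks are γ-deprotonation or enolization of the skipped dienone, conjugate addition, or β-hydride reduction in place of 1,2-addition. The fallback runs from 11 back to 12. Isopropenylmagnesium bromide with CeCl3 (an sp2 nucleophile without β-hydrogens, smaller and less basic) would give (3R,8aR)-6,8a-dimethyl-3-(prop-1-en-2-yl)-1,2,3,5,8,8a-hexahydroazulen-3-ol F10. Chemoselective hydrogenation of its 1,1-disubstituted olefin (H2, RhCl(PPh3)3, benzene) should leave both trisubstituted olefins and give 12.

**Further compounds**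
F1 | step 7 | 5-[(1R,2R)-1-methyl-2-(prop-1-en-2-yl)cyclopropyl]pent-1-en-3-ol, both carbinol epimers | C=C(C)[C@H]1C[C@@]1(C)CCC(O)C=C
F2 | step 7 | (8aR)-6,8a-dimethyl-1,2,3,3a,4,5,8,8a-octahydroazulen-3-ol, 3a-H drawn cis to the 8a-methyl, both C3 epimers | OC1CC[C@]2(C)CC=C(C)CC[C@H]12
F3 | step 7 | (8aR)-6,8a-dimethyl-2,3a,4,5,8,8a-hexahydroazulen-3(1H)-one, 3a-H drawn cis to the 8a-methyl | O=C1CC[C@]2(C)CC=C(C)CC[C@H]12
F4 | step 7 | {[(8aR)-6,8a-dimethyl-1,2,4,5,8,8a-hexahydroazulen-3-yl]oxy}trimethylsilane | C[Si](C)(C)OC1=C2CCC(C)=CC[C@@]2(C)CC1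
F5 | step 11 | 1-[(1S,2R)-2-{5-[benzyl(dimethyl)silyl]-3-hydroxypent-4-yn-1-yl}-2-methylcyclopropyl]ethan-1-one, both carbinol epimers | CC(=O)[C@H]1C[C@@]1(C)CCC(O)C#C[Si](C)(C)Cc1ccccc1
F6 | step 11 | 1-[benzyl(dimethyl)silyl]-5-[(1R,2R)-1-methyl-2-(prop-1-en-2-yl)cyclopropyl]pent-1-yn-3-ol, both carbinol epimers | C=C(C)[C@H]1C[C@@]1(C)CCC(O)C#C[Si](C)(C)Cc1ccccc1
F7 | step 11 | (8aR)-4-[benzyl(dimethyl)silyl]-6,8a-dimethyl-1,2,3,5,8,8a-hexahydroazulen-3-ol, both C3 epimers | OC1CC[C@]2(C)CC=C(C)CC([Si](C)(C)Cc3ccccc3)=C12
F8 | step 11 | (8aR)-4-[benzyl(dimethyl)silyl]-6,8a-dimethyl-1,2,8,8a-tetrahydroazulen-3(5H)-one | O=C1CC[C@]2(C)CC=C(C)CC([Si](C)(C)Cc3ccccc3)=C12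
F9 | step 11 | (3R,8aR)-4-[benzyl(dimethyl)silyl]-6,8a-dimethyl-3-(propan-2-yl)-1,2,3,5,8,8a-hexahydroazulen-3-ol | CC(C)[C@]1(O)CC[C@]2(C)CC=C(C)CC([Si](C)(C)Cc3ccccc3)=C12
F10 | step 9 | (3R,8aR)-6,8a-dimethyl-3-(prop-1-en-2-yl)-1,2,3,5,8,8a-hexahydroazulen-3-ol | CC(=C)[C@]1(O)CC[C@]2(C)CC=C(C)CC=C12
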